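**Strategy.** Labdane numbering is used. Ring A carries no functionality, and its C1–C2 bond joins two methylenes whose anchors, quaternary C10 and the gem-dimethyl carbon C4 (through C3), sit trans-diequatorial on ring B. The route therefore first builds a ring B cyclohexanone bearing a vinyl group (C1) on C10 and a 2-methylpent-4-en-2-yl group (C4–C2) on C5. Ring-closing olefin metathesis then closes ring A, forging C1=C2 and the trans-decalin in one operation. One hydrogenation saturates C1=C2 and sets C9. The side chain is joined by Negishi coupling and ring B is oxidised last.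

Key step: step 6

Remark: the (R)-configured prolinol ether catalyst in step 2 is chosen by analogy with the usual face-shielding model for diarylprolinol ether enamines; the antipodal catalyst would give the enantiomeric series.

**Step 1**
Reactants: 1 2,2-dimethylpent-4-enal
Product: 3 3,3-dimethylhex-5-enal, via enol ether 2 (not isolated)
Conditions: Ph3P(Cl)CH2OMe, KOtBu, THF, 0 °C to rt; then 2 M HCl, THF, rt
Reagents that add atoms: (methoxymethyl)triphenylphosphonium chloride, COC[P+](c1ccccc1)(c1ccccc1)c1ccccc1.[Cl-]; water, O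
Why: Wittig methoxymethylenation of the non-enolisable aldehyde followed by hydrolysis of the enol ether should give the one-carbon homologue; no stereocentre is formed.

**Step 2**
Reactants: 3 3,3-dimethylhex-5-enal; 4 but-3-en-2-one
Product: 6 (S)-4-(2-methylpent-4-en-2-yl)cyclohex-2-en-1-one, via keto aldehyde 5 (not isolated)
Conditions: (R)-2-[methoxy(diphenyl)methyl]pyrrolidine (5 mol %), ethyl 3,4-dihydroxybenzoate (20 mol %), neat, 4 °C; then LiOH, iPrOH, rt
Reagents that add atoms: none
Why: An enamine-catalysed asymmetric Michael addition should set C5 by attack on the enamine face left open by the diphenyl(methoxy)methyl group, and the intramolecular aldol condensation (Robinson-type annulation) then closes ring B.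

**Step 3**
Reactants: 6 (S)-4-(2-methylpent-4-en-2-yl)cyclohex-2-en-1-one
Product: 8 (R)-3-methyl-4-(2-methylpent-4-en-2-yl)cyclohex-2-en-1-one, via silyl enol ether 7 (not isolated)
Conditions: Me2CuLi, Me3SiCl, THF, −78 °C; then Pd(OAc)2, MeCN, rt
Reagents that add atoms: lithium dimethylcuprate, [Li+].C[Cu-]C
Why: Cuprate conjugate addition trans to the C5 substituent and Saegusa–Ito dehydrogenation of the silyl enol ether should place the C10 methyl on an sp2 carbon, so C5 remains the only stereocentre.

**Step 4**
Reactants: 8 (R)-3-methyl-4-(2-methylpent-4-en-2-yl)cyclohex-2-en-1-one; 9 2-(benzyloxy)acetaldehyde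
Product: 11 2-[2-(benzyloxy)-1-hydroxyethyl]-3-methyl-4-(2-methylpent-4-en-2-yl)-3-vinylcyclohexan-1-one (vinyl trans to the C5 side chain; mixture at C9 and C11), via lithium enolate 10 (not isolated)
Conditions: (CH2=CH)2CuLi, Et2O, −78 to −30 °C; then 9, THF, −78 °C; aq. NH4Cl
Reagents that add atoms: lithium divinylcuprate, [Li+].C=C[Cu-]C=C
Why: Conjugate addition of the vinyl cuprate anti to the bulky C5 group should fix the quaternary centre C10, and the regiodefined enolate is trapped at C9 in an aldol reaction (three-component coupling); the C9 and C11 centres are erased in step 5.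

**Step 5**
Reactants: 11 the aldol adduct
Product: 13 2-[2-(benzyloxy)ethylidene]-3-methyl-4-(2-methylpent-4-en-2-yl)-3-vinylcyclohexan-1-one (E/Z mixture), via mesylate 12 (not isolated)
Conditions: MeSO2Cl, Et3N, CH2Cl2, 0 °C; then DBU, rt
Reagents that add atoms: none
Why: Mesylation and E1cB elimination complete the aldol condensation to the 2-alkylidene ketone; the alkene geometry is irrelevant because this alkene is hydrogenated in step 7.

**Step 6**
Reactants: 13 the 2-alkylidene ketone
Product: 14 trans-fused 1-[2-(benzyloxy)ethylidene]-5,5,8a-trimethyl-3,4,4a,5,6,8a-hexahydronaphthalen-2(1H)-one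
Conditions: second-generation Grubbs catalyst RuCl2(=CHPh)(H2IMes)(PCy3) (5 mol %), CH2Cl2 (5 mM), 40 °C
Reagents that add atoms: none
Why: Ring-closing olefin metathesis by the Chauvin mechanism: the ruthenium benzylidene initiates at the unhindered allyl terminus (the carbon that becomes C2), and the resulting alkylidene undergoes [2+2] cycloaddition and cycloreversion with the C10 vinyl group, releasing ethene and forging C1=C2. The closest known reaction type is diene ring-closing metathesis to cyclohexenes bearing an allylic quaternary carbon, as used to close trans-fused decalins. Ring A is closed as a six-membered carbocycle by joining the two termini of a 1,7-diene on the preformed ring B. No stereocentre is created: the trans ring fusion follows from the trans relationship of the C10 vinyl group and the C5 side chain set in step 4, which are gauche in the diequatorial conformer. The step needs selectivity for the two monosubstituted alkenes over the C9=C11 enone alkene and for cyclisation over oligomerisation; the first is secured because that alkene is trisubstituted, conjugated and flanked by quaternary C10, the second by the gem-dimethyl group at C4 (Thorpe–Ingold effect), high dilution and loss of ethene.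

**Step 7**
Reactants: 14 the bicyclic dienone
Product: 15 trans-fused 1-(2-hydroxyethyl)-5,5,8a-trimethyloctahydronaphthalen-2(1H)-one (side chain cis to the angular methyl)
Conditions: H2 (1 atm), 10% Pd/C, EtOAc, rt
Reagents that add atoms: none
Why: Heterogeneous hydrogenation should saturate C1=C2, cleave the benzyl ether and add hydrogen to the exocyclic C9=C11 bond from the face opposite the axial C10 methyl, which places H-9 trans to that methyl and the two-carbon chain equatorial as in the target.

**Step 8**
Reactants: 15 the keto alcohol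
Product: 16 trans-fused 1-(2-iodoethyl)-5,5,8a-trimethyloctahydronaphthalen-2(1H)-one
Conditions: I2, PPh3, imidazole, CH2Cl2, 0 °C to rt
Reagents that add atoms: iodine, II
Why: Appel-type iodination converts the primary alcohol into the iodide under buffered conditions that should leave the hindered ketone and the adjacent C9 centre untouched.

**Step 9**
Reactants: 17 methyl 4-hydroxybut-2-ynoate
Product: 18 methyl (Z)-4-hydroxy-3-iodobut-2-enoate
Conditions: NaI, AcOH, 70 °C
Reagents that add atoms: sodium iodide, [Na+].[I-]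
Why: Conjugate hydroiodination of the ynoate proceeds by anti addition and should give the β-iodo enoate with iodine cis to the ester.

**Step 10**
Reactants: 18 methyl (Z)-4-hydroxy-3-iodobut-2-enoate
Product: 19 methyl (Z)-4-[(tert-butyldimethylsilyl)oxy]-3-iodobut-2-enoate
Conditions: tBuMe2SiCl, imidazole, CH2Cl2, rt
Reagents that add atoms: tert-butyldimethylsilyl chloride, CC(C)(C)[Si](C)(C)Cl
Why: Standard silylation protects the primary alcohol for the organozinc and amide-base steps that follow.

**Step 11**
Reactants: 16 the keto iodide; 19 the silylated iodo enoate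
Product: 21 methyl (E)-3-{[(tert-butyldimethylsilyl)oxy]methyl}-5-(5,5,8a-trimethyl-2-oxodecahydronaphthalen-1-yl)pent-2-enoate, via alkylzinc iodide 20 (not isolated)
Conditions: Zn dust (activated by Me3SiCl and BrCH2CH2Br), LiCl, THF, 35 °C; then 19, Pd(PPh3)4 (5 mol %), THF, rt
Reagents that add atoms: none
Why: Zinc insertion gives a ketone-tolerant alkylzinc iodide, and Negishi cross-coupling with the β-iodo enoate proceeds with retention of alkene geometry, so C12 ends up cis to the ester as in the (E)-C13=C14 bond of the target.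

**Step 12**
Reactants: 21 the keto ester
Product: 23 C7=C8 enol triflate of 21, via lithium enolate 22 (not isolated)
Conditions: LiN(iPr)2, THF, −78 °C; then N-(5-chloropyridin-2-yl)bis(trifluoromethanesulfonimide), −78 to 0 °C
Reagents that add atoms: N-(5-chloropyridin-2-yl)bis(trifluoromethanesulfonimide), Clc1ccc(nc1)N(S(=O)(=O)C(F)(F)F)S(=O)(=O)C(F)(F)F
Why: Kinetic deprotonation should occur at the less hindered C7 and not at the tertiary C9, and O-triflation of the enolate gives the enol triflate without epimerising C9.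

**Step 13**
Reactants: 23 the enol triflate
Product: 24 methyl (E)-3-{[(tert-butyldimethylsilyl)oxy]methyl}-5-(2-formyl-5,5,8a-trimethyl-1,4,4a,5,6,7,8,8a-octahydronaphthalen-1-yl)pent-2-enoate
Conditions: Pd(PPh3)4 (5 mol %), CO (1 atm), Bu3SnH (slow addition), THF, 50 °C
Reagents that add atoms: carbon monoxide, [C-]#[O+]
Why: Palladium-catalysed formylative carbonylation of the vinyl triflate (CO insertion, then reduction of the acylpalladium by the tin hydride) should install C17 as the conjugated aldehyde.

**Step 14**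
Reactants: 24 the enal
Product: 27 methyl (E)-5-(2-formyl-4-hydroxy-5,5,8a-trimethyl-1,4,4a,5,6,7,8,8a-octahydronaphthalen-1-yl)-3-(hydroxymethyl)pent-2-enoate, via silyl dienol ether 25 (not isolated), via silyl ether 26 (not isolated)
Conditions: Et3SiOTf, Et3N, CH2Cl2, −78 to 0 °C; then dimethyldioxirane, acetone/CH2Cl2, −78 to −20 °C; then HF·pyridine, THF, 0 °C to rt
Reagents that add atoms: dimethyldioxirane, CC1(C)OO1
Why: γ-Deprotonation gives the silyl dienol ether, which should be oxidised at its nucleophilic terminus C6 (vinylogous Rubottom oxidation) from the face opposite the axial methyls on C10 and C4, giving the 6-hydroxy group trans to the C10 methyl; fluoride then removes both silyl groups.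

**Step 15**
Reactants: 27 the diol
Product: 28 CNP0134813.1
Conditions: HCO2CH2CF3 (3 equiv), THF, 50 °C
Reagents that add atoms: 2,2,2-trifluoroethyl formate, O=COCC(F)(F)F
Why: Transesterification with the activated formate (chemoselective O-formylation) should be much faster at the unhindered primary allylic alcohol than at the secondary C6 alcohol flanked by C5 and the gem-dimethyl carbon.

**Compound list**

1 | 2,2-dimethylpent-4-enal | O=CC(C)(C)CC=C | starting material
2 | 1-methoxy-3,3-dimethylhexa-1,5-diene (E/Z mixture) | COC=CC(C)(C)CC=C | intermediate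
3 | 3,3-dimethylhex-5-enal | O=CCC(C)(C)CC=C | intermediate
4 | but-3-en-2-one | CC(=O)C=C | starting material
5 | (R)-2-(2-methylpent-4-en-2-yl)-5-oxohexanal | O=C[C@@H](C(C)(C)CC=C)CCC(C)=O | intermediate
6 | (S)-4-(2-methylpent-4-en-2-yl)cyclohex-2-en-1-one | O=C1C=C[C@@H](C(C)(C)CC=C)CC1 | intermediate
7 | trimethyl{[trans-3-methyl-4-(2-methylpent-4-en-2-yl)cyclohex-1-en-1-yl]oxy}silane | C[Si](C)(C)OC1=C[C@H](C)[C@@H](C(C)(C)CC=C)CC1 | intermediate
8 | (R)-3-methyl-4-(2-methylpent-4-en-2-yl)cyclohex-2-en-1-one | O=C1C=C(C)[C@@H](C(C)(C)CC=C)CC1 | intermediate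
9 | 2-(benzyloxy)acetaldehyde | O=CCOCc1ccccc1 | starting material
10 | lithium 3-methyl-4-(2-methylpent-4-en-2-yl)-3-vinylcyclohex-1-en-1-olate (vinyl trans to the C5 side chain) | [Li+].[O-]C1=C[C@](C)(C=C)[C@@H](C(C)(C)CC=C)CC1 | intermediate
11 | 2-[2-(benzyloxy)-1-hydroxyethyl]-3-methyl-4-(2-methylpent-4-en-2-yl)-3-vinylcyclohexan-1-one (mixture at C9 and C11) | O=C1C(C(O)COCc2ccccc2)[C@](C)(C=C)[C@@H](C(C)(C)CC=C)CC1 | intermediate
12 | methanesulfonate of 11 | O=C1C(C(OS(C)(=O)=O)COCc2ccccc2)[C@](C)(C=C)[C@@H](C(C)(C)CC=C)CC1 | intermediate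
13 | 2-[2-(benzyloxy)ethylidene]-3-methyl-4-(2-methylpent-4-en-2-yl)-3-vinylcyclohexan-1-one (E/Z mixture) | O=C1C(=CCOCc2ccccc2)[C@](C)(C=C)[C@@H](C(C)(C)CC=C)CC1 | intermediate
14 | trans-fused 1-[2-(benzyloxy)ethylidene]-5,5,8a-trimethyl-3,4,4a,5,6,8a-hexahydronaphthalen-2(1H)-one (C1=C2 alkene, C8 ketone, C9=C11 alkylidene) | O=C1CC[C@@H]2C(C)(C)CC=C[C@@]2(C)C1=CCOCc1ccccc1 | intermediate
15 | trans-fused 1-(2-hydroxyethyl)-5,5,8a-trimethyloctahydronaphthalen-2(1H)-one (side chain cis to the angular methyl) | O=C1CC[C@@H]2C(C)(C)CCC[C@@]2(C)[C@@H]1CCO | intermediate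
16 | trans-fused 1-(2-iodoethyl)-5,5,8a-trimethyloctahydronaphthalen-2(1H)-one | O=C1CC[C@@H]2C(C)(C)CCC[C@@]2(C)[C@@H]1CCI | intermediate
17 | methyl 4-hydroxybut-2-ynoate | COC(=O)C#CCO | starting material
18 | methyl (Z)-4-hydroxy-3-iodobut-2-enoate | I/C(CO)=C\C(=O)OC | intermediate
19 | methyl (Z)-4-[(tert-butyldimethylsilyl)oxy]-3-iodobut-2-enoate | I/C(CO[Si](C)(C)C(C)(C)C)=C\C(=O)OC | intermediate
20 | alkylzinc iodide from 16 | O=C1CC[C@@H]2C(C)(C)CCC[C@@]2(C)[C@@H]1CC[Zn]I | intermediate
21 | methyl (E)-3-{[(tert-butyldimethylsilyl)oxy]methyl}-5-(5,5,8a-trimethyl-2-oxodecahydronaphthalen-1-yl)pent-2-enoate | O=C1CC[C@@H]2C(C)(C)CCC[C@@]2(C)[C@@H]1CC/C(CO[Si](C)(C)C(C)(C)C)=C\C(=O)OC | intermediate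
22 | lithium C7=C8 enolate of 21 | [Li+].[O-]C1=CC[C@@H]2C(C)(C)CCC[C@@]2(C)[C@@H]1CC/C(CO[Si](C)(C)C(C)(C)C)=C\C(=O)OC | intermediate
23 | C7=C8 enol triflate of 21 | O=S(=O)(OC1=CC[C@@H]2C(C)(C)CCC[C@@]2(C)[C@@H]1CC/C(CO[Si](C)(C)C(C)(C)C)=C\C(=O)OC)C(F)(F)F | intermediate
24 | methyl (E)-3-{[(tert-butyldimethylsilyl)oxy]methyl}-5-(2-formyl-5,5,8a-trimethyl-1,4,4a,5,6,7,8,8a-octahydronaphthalen-1-yl)pent-2-enoate | O=CC1=CC[C@@H]2C(C)(C)CCC[C@@]2(C)[C@@H]1CC/C(CO[Si](C)(C)C(C)(C)C)=C\C(=O)OC | intermediate
25 | triethylsilyl dienol ether of 24 (C17=C8 and C6=C7) | CC[Si](CC)(CC)OC=C1C=C[C@@H]2C(C)(C)CCC[C@@]2(C)[C@@H]1CC/C(CO[Si](C)(C)C(C)(C)C)=C\C(=O)OC | intermediate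
26 | 6-(triethylsilyloxy) enal, 16-silyl ether | O=CC1=C[C@@H](O[Si](CC)(CC)CC)[C@@H]2C(C)(C)CCC[C@@]2(C)[C@@H]1CC/C(CO[Si](C)(C)C(C)(C)C)=C\C(=O)OC | intermediate
27 | methyl (E)-5-(2-formyl-4-hydroxy-5,5,8a-trimethyl-1,4,4a,5,6,7,8,8a-octahydronaphthalen-1-yl)-3-(hydroxymethyl)pent-2-enoate | O=CC1=C[C@@H](O)[C@@H]2C(C)(C)CCC[C@@]2(C)[C@@H]1CC/C(CO)=C\C(=O)OC | intermediate
28 | CNP0134813.1, methyl (E)-16-formyloxy-6-hydroxy-17-oxolabda-7,13-dien-15-oate (6-OH, H-5 and H-9 all trans to the C10 methyl) | COC(=O)/C=C(\CC[C@@H]1C(C=O)=C[C@@H](O)[C@@H]2C(C)(C)CCC[C@@]12C)COC=O | target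

**Step count.** Total: 15 steps. Longest linear sequence: 13 steps (steps 1–8 and 11–15); steps 9 and 10 prepare the coupling partner.

**Steps most likely to fail**

Step 4. The cuprate may add too slowly at C10, which lies next to the tert-alkyl-bearing C5, and the hindered enolate may be lost by proton transfer or the aldolate may revert. The fallback sets out from 8. A CuBr·SMe2-catalysed addition of CH2=CHMgBr accelerated by Me3SiCl and HMPA (THF, −78 °C) should give the isolable silyl enol ether trimethyl{[3-methyl-4-(2-methylpent-4-en-2-yl)-3-vinylcyclohex-1-en-1-yl]oxy}silane F1. A Me3SiOTf-catalysed Mukaiyama aldol-type addition of F1 to 2-(benzyloxy)acetaldehyde dimethyl acetal (CH2Cl2, −78 °C) should give the β-methoxy ketone 2-[2-(benzyloxy)-1-methoxyethyl]-3-methyl-4-(2-methylpent-4-en-2-yl)-3-vinylcyclohexan-1-one F2. DBU-promoted loss of methanol from F2 comes back to the route at 13.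

Step 14. Oxygen transfer may occur at the α-terminus C8 of the dienol ether instead of C6, or on the hindered face, and the electron-rich diene may be over-oxidised. The fallback sets out from 24 by way of 25. N-Bromosuccinimide (THF, −78 °C) should brominate the γ-terminus to give the 6-bromo enal silyl ether F3. Silver-assisted solvolysis (AgOCOCF3, aqueous acetone, rt) should replace bromide by water entering from the open face to give the 6-hydroxy enal silyl ether F4. HF·pyridine then comes back to the route at 27.

Step 7. Hydrogen may be delivered to the wrong face of the C9=C11 bond, or the allylic C12–O bond may be cleaved before the alkene is saturated. The fallback sets out from 14. Copper hydride conjugate reduction (Cu(OAc)2 and 1,2-bis(diphenylphosphino)benzene, 5 mol % each, PhSiH3, tBuOH, toluene, rt), with protonation of the copper enolate from the open face, should give the benzyl ether ketone trans-fused 1-[2-(benzyloxy)ethyl]-5,5,8a-trimethyl-3,4,4a,5,6,8a-hexahydronaphthalen-2(1H)-one F5 with C1=C2 intact. Hydrogenation of F5 over Pd/C then only saturates the ring alkene and cleaves the benzyl ether, and comes back to the route at 15.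

**Further compounds**

F1 | step 4 | trimethyl{[3-methyl-4-(2-methylpent-4-en-2-yl)-3-vinylcyclohex-1-en-1-yl]oxy}silane | C[Si](C)(C)OC1=C[C@](C)(C=C)[C@@H](C(C)(C)CC=C)CC1
F2 | step 4 | 2-[2-(benzyloxy)-1-methoxyethyl]-3-methyl-4-(2-methylpent-4-en-2-yl)-3-vinylcyclohexan-1-one | O=C1C(C(OC)COCc2ccccc2)[C@](C)(C=C)[C@@H](C(C)(C)CC=C)CC1
F3 | step 14 | 6-bromo enal silyl ether (mixture at C6) | O=CC1=CC(Br)[C@@H]2C(C)(C)CCC[C@@]2(C)[C@@H]1CC/C(CO[Si](C)(C)C(C)(C)C)=C\C(=O)OC
F4 | step 14 | 6-hydroxy enal silyl ether | O=CC1=C[C@@H](O)[C@@H]2C(C)(C)CCC[C@@]2(C)[C@@H]1CC/C(CO[Si](C)(C)C(C)(C)C)=C\C(=O)OC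
F5 | step 7 | trans-fused 1-[2-(benzyloxy)ethyl]-5,5,8a-trimethyl-3,4,4a,5,6,8a-hexahydronaphthalen-2(1H)-one | O=C1CC[C@@H]2C(C)(C)CC=C[C@@]2(C)[C@@H]1CCOCc1ccccc1
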